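The route rests on cutting the chalcone between ring A carbon C1' and the ketone carbon. In the key step the complete, side-chain-bearing resorcinol bis-MOM ether, its (R)-carbinol masked in the flask as a lithium alkoxide, is lithiated ortho to the O2' acetal and acylated by the Weinreb amide of O-MOM-p-coumaric acid. One operation delivers the whole skeleton as the enone. The step exploits the 2',4'-dioxygenation of ring A: with the side chain on C3' between the two oxygens, the only ring C–H bonds ortho to an oxygen are two equivalent ones, so metalation can only lead to C1'. The stereocenter is bought with methyl (R)-glycidate.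

Key step: step 6

Assumption: 1,3-bis(methoxymethoxy)benzene and 4-(methoxymethoxy)benzaldehyde are taken as purchasable MOM ethers.

**Step 1**
Reactants: 1 1,3-bis(methoxymethoxy)benzene; 2 methyl (2R)-oxirane-2-carboxylate (methyl (R)-glycidate)
Product: 5 methyl (2R)-3-[2,6-bis(methoxymethoxy)phenyl]-2-hydroxypropanoate, via 2-lithio-1,3-bis(methoxymethoxy)benzene 3 (not isolated), via [2,6-bis(methoxymethoxy)phenyl]magnesium bromide 4 (not isolated)
Conditions: n-BuLi, THF, 0 °C → rt; MgBr2·OEt2, 0 °C; CuI (10 mol %), then 2, −40 → −10 °C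
Reagents that add atoms: none
Why: Directed ortho-metalation removes the C2 proton flanked by both OMOM groups, and the aryl Grignard reagent 4 under copper catalysis opens the glycidate by SN2 attack at the unsubstituted C3 (organocopper epoxide opening) while the hindered aryl spares the ester, so that no bond to the stereocenter is touched and its (R) configuration is taken over from the chiral pool.

**Step 2**
Reactants: 5 methyl (2R)-3-[2,6-bis(methoxymethoxy)phenyl]-2-hydroxypropanoate
Product: 6 (2R)-3-[2,6-bis(methoxymethoxy)phenyl]-2-hydroxy-N-methoxy-N-methylpropanamide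
Conditions: MeNH(OMe)·HCl, i-PrMgCl (excess), THF, −20 → 0 °C
Reagents that add atoms: N,O-dimethylhydroxylamine hydrochloride, CNOC.Cl
Why: Aminolysis of the methyl ester by the chloromagnesium amide of N,O-dimethylhydroxylamine (Weinreb amide formation from an ester) should proceed with the hydroxyl carried as its magnesium alkoxide, which also shuts off enolisation at the stereocenter.

**Step 3**
Reactants: 6 (2R)-3-[2,6-bis(methoxymethoxy)phenyl]-2-hydroxy-N-methoxy-N-methylpropanamide; 7 5-bromo-2-methylpent-2-ene
Product: 10 (2R)-1-[2,6-bis(methoxymethoxy)phenyl]-2-hydroxy-7-methyloct-6-en-3-one, via (4-methylpent-3-en-1-yl)magnesium bromide 8 (not isolated), via the magnesium hemiaminal adduct 9 (not isolated)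
Conditions: 7, Mg, THF, rt; then 6 (8 in 3 equiv), THF, 0 °C
Reagents that add atoms: none
Why: Weinreb ketone synthesis, in which the first equivalent of 8 forms the alkoxide, the next adds once, and the N-methoxy chelate 9 holds until work-up, so that no tertiary alcohol forms and the carbinol center, not enolisable as an alkoxide, is kept.

**Step 4**
Reactants: 10 (2R)-1-[2,6-bis(methoxymethoxy)phenyl]-2-hydroxy-7-methyloct-6-en-3-one
Product: 11 (2R)-1-[2,6-bis(methoxymethoxy)phenyl]-7-methyl-3-methylideneoct-6-en-2-ol
Conditions: Ph3PCH3Br, KOt-Bu (ylide in 3 equiv), THF, 0 °C → rt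
Reagents that add atoms: methyltriphenylphosphonium bromide, C[P+](c1ccccc1)(c1ccccc1)c1ccccc1.[Br-]
Why: Wittig methylenation with excess non-stabilised ylide, in which the first equivalent turns the hydroxyl into its alkoxide (which disfavours enolisation toward C2) and the rest converts the ketone into the 1,1-disubstituted alkene without touching the stereocenter.

**Step 5**
Reactants: 12 4-(methoxymethoxy)benzaldehyde; 13 diethyl {2-[methoxy(methyl)amino]-2-oxoethyl}phosphonate
Product: 15 (2E)-N-methoxy-3-[4-(methoxymethoxy)phenyl]-N-methylprop-2-enamide, via the sodium phosphonate carbanion 14 (not isolated)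
Conditions: NaH, THF, 0 °C → rt
Reagents that add atoms: none
Why: Horner–Wadsworth–Emmons olefination of an aromatic aldehyde with an amide-stabilised phosphonate carbanion, which should give the (E)-enamide through the reversible, thermodynamically controlled addition step.

**Step 6**
Reactants: 11 (2R)-1-[2,6-bis(methoxymethoxy)phenyl]-7-methyl-3-methylideneoct-6-en-2-ol; 15 (2E)-N-methoxy-3-[4-(methoxymethoxy)phenyl]-N-methylprop-2-enamide
Product: 18 (2E)-1-{3-[(2R)-2-hydroxy-7-methyl-3-methylideneoct-6-en-1-yl]-2,4-bis(methoxymethoxy)phenyl}-3-[4-(methoxymethoxy)phenyl]prop-2-en-1-one, via the dilithiated arene alkoxide 16 (not isolated), via the lithium hemiaminal adduct 17 (not isolated)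
Conditions: n-BuLi (2.3 equiv), TMEDA, THF, −78 → 0 °C; then 15 (1.3 equiv), −78 → −20 °C
Reagents that add atoms: none
Why: The first equivalent of n-BuLi forms the lithium alkoxide and the second, bound by TMEDA and the acetal oxygens of an OMOM group, removes the adjacent ring proton (complex-induced proximity) to give 16, which adds 1,2 to the amide carbonyl of 15 to give the N,O-chelated adduct 17 that releases the ketone only on aqueous work-up. The closest known reaction type is directed ortho-metalation of aryl MOM ethers combined with the Weinreb ketone synthesis, as used to make chalcones from aryllithiums and N-methoxy-N-methylcinnamamides. No ring is closed and no stereocenter is formed; the (R)-carbinol is present as an alkoxide and cannot epimerise. The step needs ring metalation instead of benzylic or allylic deprotonation, which the chelating OMOM groups and the charge of the neighbouring alkoxide should secure, and since the two ring positions ortho to an OMOM group are interchanged by rotation about the aryl–CH2 bond only one regioisomer can form. It also needs 1,2- instead of 1,4-addition and a single acylation, which the hard aryllithium and the stable chelate 17 should secure.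

**Step 7**
Reactants: 18 (2E)-1-{3-[(2R)-2-hydroxy-7-methyl-3-methylideneoct-6-en-1-yl]-2,4-bis(methoxymethoxy)phenyl}-3-[4-(methoxymethoxy)phenyl]prop-2-en-1-one
Product: 19 (2E)-1-{2,4-dihydroxy-3-[(2R)-2-hydroxy-7-methyl-3-methylideneoct-6-en-1-yl]phenyl}-3-(4-hydroxyphenyl)prop-2-en-1-one
Conditions: 3 M aq HCl/MeOH (1:4), 25–40 °C, stopped at full conversion
Reagents that add atoms: none
Why: Acid-catalysed acetal exchange with methanol should remove the three phenolic MOM groups (the O2' group first, aided by the neighbouring carbonyl) under conditions mild enough for the allylic alcohol, both alkenes and the (E)-enone, and the stereocenter takes no part.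

**Compound list**
1 | 1,3-bis(methoxymethoxy)benzene | COCOc1cccc(OCOC)c1 | starting material
2 | methyl (2R)-oxirane-2-carboxylate | COC(=O)[C@H]1CO1 | starting material
3 | 2-lithio-1,3-bis(methoxymethoxy)benzene | [Li]c1c(OCOC)cccc1OCOC | intermediate
4 | [2,6-bis(methoxymethoxy)phenyl]magnesium bromide | Br[Mg]c1c(OCOC)cccc1OCOC | intermediate
5 | methyl (2R)-3-[2,6-bis(methoxymethoxy)phenyl]-2-hydroxypropanoate | COC(=O)[C@H](O)Cc1c(OCOC)cccc1OCOC | intermediate
6 | (2R)-3-[2,6-bis(methoxymethoxy)phenyl]-2-hydroxy-N-methoxy-N-methylpropanamide | CON(C)C(=O)[C@H](O)Cc1c(OCOC)cccc1OCOC | intermediate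
7 | 5-bromo-2-methylpent-2-ene | CC(C)=CCCBr | starting material
8 | (4-methylpent-3-en-1-yl)magnesium bromide | CC(C)=CCC[Mg]Br | intermediate
9 | bis(bromomagnesium) hemiaminal adduct of 6 and 8 | CC(C)=CCCC(O[Mg]Br)(N(C)OC)[C@H](O[Mg]Br)Cc1c(OCOC)cccc1OCOC | intermediate
10 | (2R)-1-[2,6-bis(methoxymethoxy)phenyl]-2-hydroxy-7-methyloct-6-en-3-one | CC(C)=CCCC(=O)[C@H](O)Cc1c(OCOC)cccc1OCOC | intermediate
11 | (2R)-1-[2,6-bis(methoxymethoxy)phenyl]-7-methyl-3-methylideneoct-6-en-2-ol | C=C(CCC=C(C)C)[C@H](O)Cc1c(OCOC)cccc1OCOC | intermediate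
12 | 4-(methoxymethoxy)benzaldehyde | COCOc1ccc(C=O)cc1 | starting material
13 | diethyl {2-[methoxy(methyl)amino]-2-oxoethyl}phosphonate | CCOP(=O)(CC(=O)N(C)OC)OCC | starting material
14 | sodium carbanion of 13 | CCOP(=O)([CH-]C(=O)N(C)OC)OCC.[Na+] | intermediate
15 | (2E)-N-methoxy-3-[4-(methoxymethoxy)phenyl]-N-methylprop-2-enamide | CON(C)C(=O)/C=C/c1ccc(OCOC)cc1 | intermediate
16 | lithium (2R)-1-[3-lithio-2,6-bis(methoxymethoxy)phenyl]-7-methyl-3-methylideneoct-6-en-2-olate | C=C(CCC=C(C)C)[C@H](O[Li])Cc1c(OCOC)ccc([Li])c1OCOC | intermediate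
17 | dilithium hemiaminal adduct of 16 and 15 | C=C(CCC=C(C)C)[C@H](O[Li])Cc1c(OCOC)ccc(C(O[Li])(N(C)OC)/C=C/c2ccc(OCOC)cc2)c1OCOC | intermediate
18 | (2E)-1-{3-[(2R)-2-hydroxy-7-methyl-3-methylideneoct-6-en-1-yl]-2,4-bis(methoxymethoxy)phenyl}-3-[4-(methoxymethoxy)phenyl]prop-2-en-1-one | C=C(CCC=C(C)C)[C@H](O)Cc1c(OCOC)ccc(C(=O)/C=C/c2ccc(OCOC)cc2)c1OCOC | intermediate
19 | (2E)-1-{2,4-dihydroxy-3-[(2R)-2-hydroxy-7-methyl-3-methylideneoct-6-en-1-yl]phenyl}-3-(4-hydroxyphenyl)prop-2-en-1-one | C=C(CCC=C(C)C)[C@H](O)Cc1c(O)ccc(C(=O)/C=C/c2ccc(O)cc2)c1O | target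

**Step count**
Total steps: 7. Longest linear sequence: 6 (steps 1, 2, 3, 4, 6, 7).

**Steps most likely to fail**

Step 6. The metalation of the alkoxide-bearing substrate may stall or stray (aggregation of the dianion, benzylic or allylic deprotonation, addition of n-BuLi to the allylic alkoxide), so that the ring carbanion is not formed cleanly before the amide is added. The fallback fixes the metalation site with a bromine atom set before any alkene is present and replaces C–H deprotonation by bromine–lithium exchange. It sets out from 5: NBS, MeCN, 0 °C should brominate the ring position ortho to one OMOM group and para to the other to give methyl (2R)-3-[3-bromo-2,6-bis(methoxymethoxy)phenyl]-2-hydroxypropanoate F1. The operations of steps 2, 3 and 4, to which the aryl bromide should be inert, would then give the Weinreb amide (2R)-3-[3-bromo-2,6-bis(methoxymethoxy)phenyl]-2-hydroxy-N-methoxy-N-methylpropanamide F2, the ketone (2R)-1-[3-bromo-2,6-bis(methoxymethoxy)phenyl]-2-hydroxy-7-methyloct-6-en-3-one F3 and the alkene (2R)-1-[3-bromo-2,6-bis(methoxymethoxy)phenyl]-7-methyl-3-methylideneoct-6-en-2-ol F4. Treatment of F4 with t-BuLi (3.1 equiv), THF, −78 °C forms the alkoxide and exchanges bromine for lithium, and the fallback comes back to the route at 16, which is acylated with 15 as in step 6.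

Step 4. The basic ylide may enolise the α-ketol instead of adding to it, with erosion of the stereocenter or shift of the ketol, or addition to the alkoxide-bearing ketone may stall. The fallback is a Peterson olefination through a non-basic organocerium reagent. It sets out from 10: TMSCH2MgCl/CeCl3, THF, −78 °C should add to the ketone to give (2R)-1-[2,6-bis(methoxymethoxy)phenyl]-7-methyl-3-[(trimethylsilyl)methyl]oct-6-ene-2,3-diol F5 (either C3 epimer serves). KH, THF, 0 °C → rt then eliminates the β-oxidosilane, and the fallback comes back to the route at 11.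

Step 7. The Brønsted acid may protonate the 1,1-disubstituted alkene or ionise the allylic alcohol, after which a neighbouring phenol can close onto the side chain. Methanol may also add to the trisubstituted alkene, or the 2'-hydroxychalcone may close to the flavanone. The fallback exchanges the acetals for silyl ethers under buffered, aprotic conditions and then removes silicon with mild base. It sets out from 18: TMSOTf, 2,2'-bipyridyl, MeCN, 0 °C → rt should convert the three aryl MOM ethers into aryl trimethylsilyl ethers and silylate the carbinol, giving the tetrakis(trimethylsilyl) ether of the target F6. K2CO3, MeOH, 0 °C then removes the four silyl groups, and the fallback comes back to the route at 19.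

**Further compounds**
F1 | step 6 | methyl (2R)-3-[3-bromo-2,6-bis(methoxymethoxy)phenyl]-2-hydroxypropanoate | COC(=O)[C@H](O)Cc1c(OCOC)ccc(Br)c1OCOC
F2 | step 6 | (2R)-3-[3-bromo-2,6-bis(methoxymethoxy)phenyl]-2-hydroxy-N-methoxy-N-methylpropanamide | CON(C)C(=O)[C@H](O)Cc1c(OCOC)ccc(Br)c1OCOC
F3 | step 6 | (2R)-1-[3-bromo-2,6-bis(methoxymethoxy)phenyl]-2-hydroxy-7-methyloct-6-en-3-one | CC(C)=CCCC(=O)[C@H](O)Cc1c(OCOC)ccc(Br)c1OCOC
F4 | step 6 | (2R)-1-[3-bromo-2,6-bis(methoxymethoxy)phenyl]-7-methyl-3-methylideneoct-6-en-2-ol | C=C(CCC=C(C)C)[C@H](O)Cc1c(OCOC)ccc(Br)c1OCOC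
F5 | step 4 | (2R)-1-[2,6-bis(methoxymethoxy)phenyl]-7-methyl-3-[(trimethylsilyl)methyl]oct-6-ene-2,3-diol | CC(C)=CCCC(O)(C[Si](C)(C)C)[C@H](O)Cc1c(OCOC)cccc1OCOC
F6 | step 7 | (2E)-1-{3-[(2R)-7-methyl-3-methylidene-2-(trimethylsilyloxy)oct-6-en-1-yl]-2,4-bis(trimethylsilyloxy)phenyl}-3-[4-(trimethylsilyloxy)phenyl]prop-2-en-1-one | C=C(CCC=C(C)C)[C@H](O[Si](C)(C)C)Cc1c(O[Si](C)(C)C)ccc(C(=O)/C=C/c2ccc(O[Si](C)(C)C)cc2)c1O[Si](C)(C)C
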